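Cuts: both pyranones are opened at O1–C2 and C2–C3, giving 1,3-diketones that come from an o-hydroxyacetophenone and an aroyl chloride. Unit 2 (the 6-aryloxyflavone) is also cut at C4–C4a, and ring B of unit 1 (the 7-methoxyflavone) at C2'–C3' and C4'–C5'.
Feature used: ring B of unit 1 is a benzene ring with only two substituents, in a 1,4 relation. C1' is bound to C2 of its pyranone, and C4' to the ether oxygen that leads to the crowded C6 of unit 2, which sits between the oxygenated C5 and C7.
A 2-pyranone with an ester on C5 supplies C5', C6', C1' and C2'. An aryl ethynyl ether supplies C3' and C4', with the hindered aryl–oxygen bond already in place.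
Forward: ring A of unit 2 is bought and its 4-hydroxyl becomes an ethynyl ether. Ring B of unit 1 is built in step 5 and CHO is exchanged for OH. The pyranone of unit 2 closes in step 10 and that of unit 1 in step 14, and hydrogenolysis ends the route.
Stereochemistry: the target has no stereocentre. Only regiochemistry has to be controlled: para orientation in step 5 and closure onto the single free hydroxyl in step 10.
Key step: step 5

Remark: the 1,2-dichlorovinyl ethers are drawn as the E isomers expected from anti addition to dichloroacetylene (the geometry disappears in step 4), and the 1,3-diketones are drawn in the diketo form.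

Step 1
Reactants: 1 3,4,5-trihydroxybenzaldehyde; 2 trichloroethylene
Product: 4 4-[(E)-1,2-dichloroethenyloxy]-3,5-dihydroxybenzaldehyde, via dichloroacetylene 3 (not isolated)
Conditions: K2CO3 (1.1 equiv), 2 (1.2 equiv), degassed DMF, 60 °C, under argon
Reagents that add atoms: none
Why: K2CO3 strips HCl from 2 to give the strongly electrophilic alkyne 3, a phenoxide adds to it in the anti sense (the established aryl 1,2-dichlorovinyl ether synthesis), and with about one equivalent of base only the hydroxyl para to the formyl group, the most acidic of the three, is ionised, which is the same bias that makes alkylation of gallates and protocatechualdehyde 4-O-selective.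

Step 2
Reactants: 4 4-[(E)-1,2-dichloroethenyloxy]-3,5-dihydroxybenzaldehyde
Product: 5 3,5-bis(benzyloxy)-4-[(E)-1,2-dichloroethenyloxy]benzaldehyde
Conditions: BnBr (2.3 equiv), K2CO3 (2.5 equiv), DMF, rt
Reagents that add atoms: benzyl bromide, BrCc1ccccc1
Why: Williamson ether synthesis on the two remaining, equivalent phenols, run at room temperature where the aldehyde and the dichlorovinyl ether are inert to K2CO3 and fast benzylation leaves the neighbouring phenoxides no time to attack the vinyl chloride.

Step 3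
Reactants: 5 3,5-bis(benzyloxy)-4-[(E)-1,2-dichloroethenyloxy]benzaldehyde
Product: 6 2-{3,5-bis(benzyloxy)-4-[(E)-1,2-dichloroethenyloxy]phenyl}-1,3-dioxolane
Conditions: HOCH2CH2OH (5 equiv), PPTS (cat.), toluene, reflux, Dean–Stark trap
Reagents that add atoms: ethylene glycol, OCCO
Why: Acid-catalysed acetalisation with azeotropic removal of water masks the aldehyde against n-BuLi, and the electron-poor dichlorovinyl ether is not attacked by a pyridinium acid.

Step 4
Reactants: 6 2-{3,5-bis(benzyloxy)-4-[(E)-1,2-dichloroethenyloxy]phenyl}-1,3-dioxolane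
Product: 9 2-[3,5-bis(benzyloxy)-4-(ethynyloxy)phenyl]-1,3-dioxolane, via chloroethynyl ether 7 (not isolated), via lithium acetylide 8 (not isolated)
Conditions: n-BuLi (2.3 equiv), THF, −78 to −40 °C; H2O, −78 °C; quick filtration through Et3N-deactivated silica, used at once
Reagents that add atoms: none
Why: Standard conversion of a 1,2-dichlorovinyl ether into an ynol ether, in which the first n-BuLi removes the vinyl proton so that LiCl leaves to give 7, the second exchanges chlorine for lithium to give 8, and water protonates the acetylide, while benzyl ethers and dioxolane are untouched at −78 °C.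

Step 5
Reactants: 9 2-[3,5-bis(benzyloxy)-4-(ethynyloxy)phenyl]-1,3-dioxolane; 10 methyl coumalate (methyl 2-oxo-2H-pyran-5-carboxylate)
Product: 12 methyl 4-[2,6-bis(benzyloxy)-4-(1,3-dioxolan-2-yl)phenoxy]benzoate, via bridged lactone 11 (not isolated)
Conditions: 10 (1.5 equiv), toluene, 110 °C, sealed tube, under argon
Reagents that add atoms: none
Why: The electron-poor diene of 10 (pyranone C3 to C6) and the electron-rich triple bond of 9 combine in a concerted but asynchronous inverse-electron-demand (4+2) cycloaddition to the bridged lactone 11, which expels CO2 in a retro-(4+2) at the same temperature, so ring B of unit 1 emerges aromatic without any oxidant. The closest known reaction type is the Diels–Alder/decarboxylation of methyl coumalate with alkoxyalkynes, ketene acetals and enol ethers, which gives para-substituted benzoates. The one ring that persists, the benzene ring, is closed intermolecularly by two new C–C bonds, C2'–C3' (pyranone C6 to the terminal alkyne carbon) and C4'–C5' (the oxygen-bearing alkyne carbon to pyranone C3), with four ring carbons from 10 and two from 9. The two bridgehead stereocentres of 11 arise as a racemate, are tied to each other by the cage and vanish with CO2, so the product has none. The selectivity needed is regioselectivity, and polarity secures it because the terminal carbon β to oxygen carries the largest HOMO coefficient of 9 and pyranone C6, vinylogous to both the ester and the lactone carbonyl, the largest LUMO coefficient of 10, which places the aryloxy group para to the ester. An aryl ynol ether has no β-hydrogen for retro-ene collapse to a ketene, its two ortho benzyloxy groups hinder self-addition, and acetal, benzyl ethers and ester are inert to neutral heating.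

Step 6
Reactants: 12 methyl 4-[2,6-bis(benzyloxy)-4-(1,3-dioxolan-2-yl)phenoxy]benzoate
Product: 13 methyl 4-[2,6-bis(benzyloxy)-4-formylphenoxy]benzoate
Conditions: 1 M HCl, THF, rt
Reagents that add atoms: water, O
Why: Acid hydrolysis of the cyclic acetal, under which the methyl ester, benzyl ethers and diaryl ether are stable.

Step 7
Reactants: 13 methyl 4-[2,6-bis(benzyloxy)-4-formylphenoxy]benzoate
Product: 15 methyl 4-[2,6-bis(benzyloxy)-4-hydroxyphenoxy]benzoate, via aryl formate 14 (not isolated)
Conditions: mCPBA, CH2Cl2, 0 °C to rt; aq NaHCO3 wash; then K2CO3 (cat.), MeOH, rt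
Reagents that add atoms: 3-chloroperoxybenzoic acid (mCPBA), OOC(=O)c1cccc(Cl)c1
Why: Baeyer–Villiger (Dakin-type) oxidation, the routine path from 4-aryloxybenzaldehydes to 4-aryloxyphenols, in which the oxygen-rich aryl group migrates in preference to hydride and mild methanolysis of formate 14 frees a symmetric phenol while the methyl ester can only exchange with its own alcohol.

Step 8
Reactants: 15 methyl 4-[2,6-bis(benzyloxy)-4-hydroxyphenoxy]benzoate
Product: 17 methyl 4-[3-acetyl-2,6-bis(benzyloxy)-4-hydroxyphenoxy]benzoate, via ketiminium chloride 16 (not isolated)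
Conditions: MeCN, ZnCl2 (0.3 equiv), HCl gas, Et2O–CH2Cl2, 0 °C; then H2O–MeOH, 65 °C
Reagents that add atoms: acetonitrile, CC#N; water, O
Why: Houben–Hoesch acylation, the classical entry to 2-hydroxy-4,5,6-trialkoxyacetophenones, which should work because the two free ring positions are equivalent and each lies ortho to OH and ortho and para to a benzyloxy group, the para position is blocked, the benzoate ring is deactivated, the protonated imine prevents a second attack, and HCl/ZnCl2 at 0 °C is mild enough for aryl benzyl ethers and the ester.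

Step 9
Reactants: 17 methyl 4-[3-acetyl-2,6-bis(benzyloxy)-4-hydroxyphenoxy]benzoate; 18 4-(benzyloxy)benzoyl chloride
Product: 20 methyl 4-[2,6-bis(benzyloxy)-3-{3-[4-(benzyloxy)phenyl]-3-oxopropanoyl}-4-hydroxyphenoxy]benzoate, via dilithium enolate 19 (not isolated)
Conditions: LiN(SiMe3)2 (3.2 equiv), THF, −78 to −20 °C; 18 (1.05 equiv), −78 °C to rt; 1 M HCl
Reagents that add atoms: none
Why: Claisen-type C-acylation of a preformed lithium enolate by an aroyl chloride, the one-flask form of the Baker–Venkataraman diketone synthesis, in which the acid chloride is far more electrophilic than the methyl benzoate of 17 and the third equivalent of base stores the product as its unreactive enolate.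

Step 10
Reactants: 20 methyl 4-[2,6-bis(benzyloxy)-3-{3-[4-(benzyloxy)phenyl]-3-oxopropanoyl}-4-hydroxyphenoxy]benzoate
Product: 21 methyl 4-({5,7-bis(benzyloxy)-2-[4-(benzyloxy)phenyl]-4-oxo-4H-chromen-6-yl}oxy)benzoate
Conditions: NaOAc, AcOH, 100 °C
Reagents that add atoms: none
Why: Cyclodehydration of an o-hydroxyaryl 1,3-diketone closes the pyranone of unit 2, and because only the hydroxyl that replaced the formyl carbon is free, O1 can form only there, which fixes the aryloxy group at C6 and not C8, while buffered acetic acid spares the benzyl ethers.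

Step 11
Reactants: 21 methyl 4-({5,7-bis(benzyloxy)-2-[4-(benzyloxy)phenyl]-4-oxo-4H-chromen-6-yl}oxy)benzoate
Product: 22 4-({5,7-bis(benzyloxy)-2-[4-(benzyloxy)phenyl]-4-oxo-4H-chromen-6-yl}oxy)benzoic acid
Conditions: LiOH (3 equiv), THF–MeOH–H2O, rt; then 1 M HCl
Reagents that add atoms: lithium hydroxide, [Li+].[OH-]
Why: Saponification of an unhindered methyl benzoate, which at room temperature is faster than hydroxide attack at C2 of the flavone.

Step 12
Reactants: 22 4-({5,7-bis(benzyloxy)-2-[4-(benzyloxy)phenyl]-4-oxo-4H-chromen-6-yl}oxy)benzoic acid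
Product: 23 4-({5,7-bis(benzyloxy)-2-[4-(benzyloxy)phenyl]-4-oxo-4H-chromen-6-yl}oxy)benzoyl chloride
Conditions: (COCl)2 (1.5 equiv), DMF (cat.), CH2Cl2, 0 °C to rt; evaporation
Reagents that add atoms: oxalyl chloride, ClC(=O)C(=O)Cl
Why: Acid chloride formation with oxalyl chloride under DMF catalysis, mild enough for benzyl ethers, the diaryl ether and the flavone.

Step 13
Reactants: 23 4-({5,7-bis(benzyloxy)-2-[4-(benzyloxy)phenyl]-4-oxo-4H-chromen-6-yl}oxy)benzoyl chloride; 24 2',6'-dihydroxy-4'-methoxyacetophenone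
Product: 26 1-(2,6-dihydroxy-4-methoxyphenyl)-3-[4-({5,7-bis(benzyloxy)-2-[4-(benzyloxy)phenyl]-4-oxo-4H-chromen-6-yl}oxy)phenyl]propane-1,3-dione, via trilithium enolate 25 (not isolated)
Conditions: 24, LiN(SiMe3)2 (4.2 equiv), THF, −78 to −10 °C; 23 in THF, −78 °C to rt; 1 M HCl
Reagents that add atoms: none
Why: The same enolate C-acylation as in step 9, run on the trilithium salt of the unprotected dihydroxyacetophenone so that unit 1 needs no protecting group, with the carbon terminus of the enolate as the most nucleophilic site and the acid chloride as the only strong electrophile present.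

Step 14
Reactants: 26 1-(2,6-dihydroxy-4-methoxyphenyl)-3-[4-({5,7-bis(benzyloxy)-2-[4-(benzyloxy)phenyl]-4-oxo-4H-chromen-6-yl}oxy)phenyl]propane-1,3-dione
Product: 27 5,7-bis(benzyloxy)-2-[4-(benzyloxy)phenyl]-6-[4-(5-hydroxy-7-methoxy-4-oxo-4H-chromen-2-yl)phenoxy]-4H-chromen-4-one (tri-O-benzylneocryptomerin)
Conditions: NaOAc, AcOH, 100 °C
Reagents that add atoms: none
Why: Cyclodehydration as in step 10 closes the pyranone of unit 1, and since the two hydroxyls flanking the ketone are equivalent by symmetry, closure on either one gives the same 5-hydroxy-7-methoxyflavone.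

Step 15
Reactants: 27 tri-O-benzylneocryptomerin
Product: 28 neocryptomerin
Conditions: H2 (1 atm), Pd/C, THF–MeOH, rt
Reagents that add atoms: none
Why: Hydrogenolysis of the three aryl benzyl ethers over palladium, which at atmospheric pressure leaves the methyl ether, the diaryl ether and both conjugated pyranones intact.

Compound list
1 | 3,4,5-trihydroxybenzaldehyde | O=Cc1cc(O)c(O)c(O)c1 | starting material
2 | trichloroethylene | ClC=C(Cl)Cl | starting material
3 | dichloroacetylene (formed in the flask) | ClC#CCl | intermediate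
4 | 4-[(E)-1,2-dichloroethenyloxy]-3,5-dihydroxybenzaldehyde | O=Cc1cc(O)c(O/C(Cl)=C\Cl)c(O)c1 | intermediate
5 | 3,5-bis(benzyloxy)-4-[(E)-1,2-dichloroethenyloxy]benzaldehyde | O=Cc1cc(OCc2ccccc2)c(O/C(Cl)=C\Cl)c(OCc3ccccc3)c1 | intermediate
6 | 2-{3,5-bis(benzyloxy)-4-[(E)-1,2-dichloroethenyloxy]phenyl}-1,3-dioxolane | Cl/C=C(Cl)\Oc1c(OCc2ccccc2)cc(cc1OCc3ccccc3)C4OCCO4 | intermediate
7 | 2-[3,5-bis(benzyloxy)-4-(chloroethynyloxy)phenyl]-1,3-dioxolane (formed in the flask) | ClC#COc1c(OCc2ccccc2)cc(cc1OCc3ccccc3)C4OCCO4 | intermediate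
8 | lithium acetylide of 9 (formed in the flask) | [Li]C#COc1c(OCc2ccccc2)cc(cc1OCc3ccccc3)C4OCCO4 | intermediate
9 | 2-[3,5-bis(benzyloxy)-4-(ethynyloxy)phenyl]-1,3-dioxolane | C#COc1c(OCc2ccccc2)cc(cc1OCc3ccccc3)C4OCCO4 | intermediate
10 | methyl coumalate | COC(=O)C1=COC(=O)C=C1 | starting material
11 | methyl 8-[2,6-bis(benzyloxy)-4-(1,3-dioxolan-2-yl)phenoxy]-3-oxo-2-oxabicyclo[2.2.2]octa-5,7-diene-6-carboxylate (bridged lactone, racemic, one enantiomer drawn, formed in the flask) | COC(=O)C1=C[C@H]2C(=O)O[C@@H]1C=C2Oc3c(OCc4ccccc4)cc(cc3OCc5ccccc5)C6OCCO6 | intermediate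
12 | methyl 4-[2,6-bis(benzyloxy)-4-(1,3-dioxolan-2-yl)phenoxy]benzoate | COC(=O)c1ccc(cc1)Oc2c(OCc3ccccc3)cc(cc2OCc4ccccc4)C5OCCO5 | intermediate
13 | methyl 4-[2,6-bis(benzyloxy)-4-formylphenoxy]benzoate | COC(=O)c1ccc(cc1)Oc2c(OCc3ccccc3)cc(C=O)cc2OCc4ccccc4 | intermediate
14 | methyl 4-[2,6-bis(benzyloxy)-4-(formyloxy)phenoxy]benzoate (carried on crude) | COC(=O)c1ccc(cc1)Oc2c(OCc3ccccc3)cc(OC=O)cc2OCc4ccccc4 | intermediate
15 | methyl 4-[2,6-bis(benzyloxy)-4-hydroxyphenoxy]benzoate | COC(=O)c1ccc(cc1)Oc2c(OCc3ccccc3)cc(O)cc2OCc4ccccc4 | intermediate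
16 | ketiminium chloride of 17 (formed in the flask) | COC(=O)c1ccc(cc1)Oc2c(OCc3ccccc3)cc(O)c(C(C)=[NH2+])c2OCc4ccccc4.[Cl-] | intermediate
17 | methyl 4-[3-acetyl-2,6-bis(benzyloxy)-4-hydroxyphenoxy]benzoate | COC(=O)c1ccc(cc1)Oc2c(OCc3ccccc3)cc(O)c(C(C)=O)c2OCc4ccccc4 | intermediate
18 | 4-(benzyloxy)benzoyl chloride | O=C(Cl)c1ccc(OCc2ccccc2)cc1 | starting material
19 | dilithium phenoxide-enolate of 17 (formed in the flask) | COC(=O)c1ccc(cc1)Oc2c(OCc3ccccc3)cc(O[Li])c(C(=C)O[Li])c2OCc4ccccc4 | intermediate
20 | methyl 4-[2,6-bis(benzyloxy)-3-{3-[4-(benzyloxy)phenyl]-3-oxopropanoyl}-4-hydroxyphenoxy]benzoate | COC(=O)c1ccc(cc1)Oc2c(OCc3ccccc3)cc(O)c(C(=O)CC(=O)c4ccc(OCc5ccccc5)cc4)c2OCc6ccccc6 | intermediate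
21 | methyl 4-({5,7-bis(benzyloxy)-2-[4-(benzyloxy)phenyl]-4-oxo-4H-chromen-6-yl}oxy)benzoate | COC(=O)c1ccc(cc1)Oc2c(OCc3ccccc3)cc4oc(cc(=O)c4c2OCc5ccccc5)-c6ccc(OCc7ccccc7)cc6 | intermediate
22 | 4-({5,7-bis(benzyloxy)-2-[4-(benzyloxy)phenyl]-4-oxo-4H-chromen-6-yl}oxy)benzoic acid | OC(=O)c1ccc(cc1)Oc2c(OCc3ccccc3)cc4oc(cc(=O)c4c2OCc5ccccc5)-c6ccc(OCc7ccccc7)cc6 | intermediate
23 | 4-({5,7-bis(benzyloxy)-2-[4-(benzyloxy)phenyl]-4-oxo-4H-chromen-6-yl}oxy)benzoyl chloride | ClC(=O)c1ccc(cc1)Oc2c(OCc3ccccc3)cc4oc(cc(=O)c4c2OCc5ccccc5)-c6ccc(OCc7ccccc7)cc6 | intermediate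
24 | 2',6'-dihydroxy-4'-methoxyacetophenone | COc1cc(O)c(C(C)=O)c(O)c1 | starting material
25 | trilithium bis(phenoxide)-enolate of 24 (formed in the flask) | COc1cc(O[Li])c(C(=C)O[Li])c(O[Li])c1 | intermediate
26 | 1-(2,6-dihydroxy-4-methoxyphenyl)-3-[4-({5,7-bis(benzyloxy)-2-[4-(benzyloxy)phenyl]-4-oxo-4H-chromen-6-yl}oxy)phenyl]propane-1,3-dione | COc1cc(O)c(C(=O)CC(=O)c2ccc(cc2)Oc3c(OCc4ccccc4)cc5oc(cc(=O)c5c3OCc6ccccc6)-c7ccc(OCc8ccccc8)cc7)c(O)c1 | intermediate
27 | tri-O-benzylneocryptomerin, 5,7-bis(benzyloxy)-2-[4-(benzyloxy)phenyl]-6-[4-(5-hydroxy-7-methoxy-4-oxo-4H-chromen-2-yl)phenoxy]-4H-chromen-4-one | COc1cc(O)c2c(=O)cc(oc2c1)-c3ccc(cc3)Oc4c(OCc5ccccc5)cc6oc(cc(=O)c6c4OCc7ccccc7)-c8ccc(OCc9ccccc9)cc8 | intermediate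
28 | neocryptomerin, 5,7-dihydroxy-6-[4-(5-hydroxy-7-methoxy-4-oxo-4H-chromen-2-yl)phenoxy]-2-(4-hydroxyphenyl)-4H-chromen-4-one | COc1cc(O)c2c(=O)cc(-c3ccc(Oc4c(O)cc5oc(-c6ccc(O)cc6)cc(=O)c5c4O)cc3)oc2c1 | target

Total step count: 15. Longest linear sequence: 15 steps, from 1 to 28. Compounds 2, 10, 18 and 24 enter as purchased materials.

Steps most likely to fail

Step 5. Oligomerisation or adventitious hydration of the terminal ynol ether may outrun the cycloaddition, which is slowed by the bulky and only moderately donating aryloxy group. Stronger heating could also erode the para orientation. The fallback keeps the same two ring bonds, sets out from 6 and comes back at 13. Acetylide 8, generated from 6 as in step 4, is quenched with Me3SiCl instead of water to give 2-{3,5-bis(benzyloxy)-4-[(trimethylsilyl)ethynyloxy]phenyl}-1,3-dioxolane F1, a capped ynol ether that can be purified, stored and heated harder. With 10 in xylene at about 140 °C it should pass through the silylated bridged lactone F2, and loss of CO2 should give methyl 4-[2,6-bis(benzyloxy)-4-(1,3-dioxolan-2-yl)phenoxy]-3-(trimethylsilyl)benzoate F3. Brief treatment with CF3CO2H in wet CH2Cl2 should bring about ipso-protodesilylation ortho to the aryloxy group and open the acetal in the same operation, which gives 13.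

Step 1. More than one hydroxyl may add to dichloroacetylene, a neighbouring hydroxyl may close onto the dichlorovinyl group, and the pyrogallol may be oxidised by air under base. The fallback removes the free neighbouring hydroxyls before the vinyl ether is made, sets out from 1 and comes back at 5. Exhaustive benzylation (BnBr, K2CO3, DMF) gives 3,4,5-tris(benzyloxy)benzaldehyde F4. The central, out-of-plane ether is then cleaved with AlCl3 in CH2Cl2 at low temperature, the Lewis-acid dealkylation that singles out the 4-alkoxy group of 3,4,5-trialkoxybenzaldehydes, to give 3,5-bis(benzyloxy)-4-hydroxybenzaldehyde F5. With its single hydroxyl, F5 is treated with 2 and K2CO3 in DMF at 70 °C and should give 5 directly.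

Step 8. Benzyl groups may be lost or migrate to carbon under acid, or the activated nitrile may be captured at the phenolic oxygen instead of at carbon. The fallback avoids acid and electrophilic acylation altogether, sets out from 15, comes back at 21 and bypasses steps 8 to 10. Mono-iodination ortho to the hydroxyl with N-iodosuccinimide (1 equiv, MeCN, 0 °C) gives methyl 4-[2,6-bis(benzyloxy)-4-hydroxy-3-iodophenoxy]benzoate F6. Carbonylative coupling with commercial 1-(benzyloxy)-4-ethynylbenzene under CO, with PdCl2(PPh3)2 as catalyst in Et2NH at 60 to 80 °C, should give the alkynone F7. The secondary amine steers F7 into 6-endo closure onto the free hydroxyl, the known carbonylative annulation of o-iodophenols to flavones, and this yields 21.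

Further compounds
F1 | step 5 | 2-{3,5-bis(benzyloxy)-4-[(trimethylsilyl)ethynyloxy]phenyl}-1,3-dioxolane | C[Si](C)(C)C#COc1c(OCc2ccccc2)cc(cc1OCc3ccccc3)C4OCCO4
F2 | step 5 | methyl 8-[2,6-bis(benzyloxy)-4-(1,3-dioxolan-2-yl)phenoxy]-3-oxo-7-(trimethylsilyl)-2-oxabicyclo[2.2.2]octa-5,7-diene-6-carboxylate (silylated bridged lactone, racemic, one enantiomer drawn) | COC(=O)C1=C[C@H]2C(=O)O[C@@H]1C([Si](C)(C)C)=C2Oc3c(OCc4ccccc4)cc(cc3OCc5ccccc5)C6OCCO6
F3 | step 5 | methyl 4-[2,6-bis(benzyloxy)-4-(1,3-dioxolan-2-yl)phenoxy]-3-(trimethylsilyl)benzoate | COC(=O)c1ccc(Oc2c(OCc3ccccc3)cc(cc2OCc4ccccc4)C5OCCO5)c(c1)[Si](C)(C)C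
F4 | step 1 | 3,4,5-tris(benzyloxy)benzaldehyde | O=Cc1cc(OCc2ccccc2)c(OCc3ccccc3)c(OCc4ccccc4)c1
F5 | step 1 | 3,5-bis(benzyloxy)-4-hydroxybenzaldehyde | O=Cc1cc(OCc2ccccc2)c(O)c(OCc3ccccc3)c1
F6 | step 8 | methyl 4-[2,6-bis(benzyloxy)-4-hydroxy-3-iodophenoxy]benzoate | COC(=O)c1ccc(cc1)Oc2c(OCc3ccccc3)cc(O)c(I)c2OCc4ccccc4
F7 | step 8 | methyl 4-[2,6-bis(benzyloxy)-3-{3-[4-(benzyloxy)phenyl]prop-2-ynoyl}-4-hydroxyphenoxy]benzoate (alkynone) | COC(=O)c1ccc(cc1)Oc2c(OCc3ccccc3)cc(O)c(C(=O)C#Cc4ccc(OCc5ccccc5)cc4)c2OCc6ccccc6
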